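## Analysis of the target

The target is a linear pentameric phlorotannin, C30H22O16: five benzene rings joined by four diaryl ether oxygens, with twelve free phenolic hydroxyls and no stereocentre. With the rings lettered A to E, ring A is a 2,4,6-trihydroxyphenyl group bound through A1. Ring B carries the ether to ring A at B1, hydroxyls at B3 and B5 and the ether to ring C at B4. Ring C carries the ether from ring B at C1, the ether to ring D at the neighbouring C2 and hydroxyls at C3 and C5. Ring D repeats the pattern of ring B, and ring E is a 3,4,5-trihydroxyphenyl group bound through E1. Every ether oxygen therefore joins a carbon lying between two oxygen-bearing neighbours (A1, B4, C2, D4) to a less crowded carbon (B1, C1, D1, E1), so all four C–O bonds are hindered, electron-rich diaryl ethers, for which aryl halide couplings are least dependable. The free polyphenol is oxidised easily in air, above all under base, so the oxygens must travel masked, and the molecule has no symmetry that would allow two-directional assembly. The plan rests on ring B: B1, B3 and B5 are the alternating oxygens of a folded triketide chain, and B4, between B3 and B5, carries the ether to ring C. Ring B can thus be made from an open six-carbon chain on which the ring A oxygen and the ring C oxygen are bound to non-aromatic carbons.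

## Retrosynthetic reasoning

**24 to 23.** The last operation cleaves ten O–CH3 bonds. Methyl ethers are the smallest mask beside the crowded ether carbons and withstand copper catalysis, peracid, hydride, Grignard reagent and phenoxide base. The two ring B hydroxyls of 23 need no mask because they appear only one step earlier. The forward reaction has to remove all ten methyl groups without cutting a diaryl ether.

**23 to 17 and 20.** Ring B is opened at the ether bond O–B1 and at the ring bond B4–B5. This takes the two most awkward linkages off the list of aryl couplings. The oxygen of 20, a phenol with both ortho positions occupied, is bonded to the sp carbon C3 of 17, and the ring C oxygen already sits on C6, the carbon that becomes B4. Forward, the phenoxide of 20 must add to C3, and C6 must then acylate itself with the ester carbon C1; chain carbons C3, C4, C5, C6, C1, C2 become B1 to B6. A free alkoxide would displace the ring A aryloxy group from the intermediate enol ether by addition–elimination, so the phenoxide of 20, in excess, is planned as the only base and exchange at B1 is then degenerate. Ring D has the same oxygen pattern, but ring B is where the two large halves meet and where the most hindered phenol must be attached, so the cut is made there.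

**17 to 14 and 15, through 16.** The C5 ketone is taken back to a carbinol and the C2–C3 bond is cut. Once C5 is a ketone, the C2 methylene lies between an ester and an activated alkyne and is very easily deprotonated. The ketone is therefore unveiled last, by a neutral oxidation of 16. The two ester carbons are joined to the alkyne terminus of 14 with 15 under copper catalysis, which needs no base. This avoids oxidising and esterifying a hydroxy ynone or a free ynone acid. The ester is ethyl because 15 is the commercial diazo ester; its alkoxy group is lost in the ring closure.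

**14 to 9, 10 and 13, through 11 and 12.** The C4–C5 bond is cut to aldehyde 12 and alkynyl Grignard reagent 13. The O–C6 bond is cut to phenol 9 and chloroamide 10, so the ring C oxygen is alkylated by simple SN2 chemistry. The amide 11 is reduced to 12 without acid, because aryloxyacetaldehydes of electron-rich phenols cyclise onto the ring under acid.

**9 to 5 and 6, through 7.** The C1 hydroxyl is traced back to a formyl group and the C2–O bond is cut on the ring C side. The formyl group of 6 serves twice: it activates the neighbouring bromide for copper-mediated substitution, and peracid then exchanges it for the oxygen. The crowded carbon C2 is made the electrophile, so that the nucleophile 5 is a phenol with both ortho positions free.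

**5 to 1 and 2, through 3.** The same tactic is used one ring further on: the D1 hydroxyl comes from a formyl group, and the D4–O bond is cut on the ring D side. The para formyl group of 2 activates the bromide, and 1 has no ortho substituent.

**20 to 18.** The air-sensitive phenol 20 is made when needed from aldehyde 18 by formyl-to-hydroxyl exchange.

## Alternatives that were turned down

**Alternative 1:** Ring C is disconnected at both ether carbons. The C1–O bond to ring B and a C2–I bond, a placeholder for the later ether to ring D, are formed together on an aryne.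
- *Forward key step:* fluoride releases the dimethoxy aryne from silyl triflate A3. The caesium salt of the A–B phenol A2 adds at C1, and the aryl anion left at C2 takes iodine from an iodine donor to give the trimer iodide A1.
- *For:* two neighbouring positions of ring C are loaded in one metal-free operation. The C3 methoxy group directs the nucleophile to C1 and stabilises the anion at C2.
- *Against:* an aryl anion beside an aryloxy group is protonated by any proton source much faster than a bimolecular iodine transfer can capture it, and the iodine donor is also exposed to fluoride and phenoxide. A2 already contains the crowded A–B ether, which must be made by a coupling. A1 must still be coupled at an iodide flanked by a methoxy and an aryloxy group, the most hindered ether formation of the whole series. A3 itself takes several steps.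
- *Comparison:* it is stronger in convergence, joining two halves at the middle ring, and probably shorter. The chosen route offers instead two ethers formed on non-aromatic carbons, no anion-capture race, and only two copper couplings, both on bromides activated by a formyl group.

**Alternative 2:** Ring A is cut at the A1–A2 ring bond and unfolded to the triketo ester A5, which carries ring B as an aryloxy group on its terminal carbon.
- *Forward key step:* base closes A5 by attack of the aryloxy-bearing carbon on the ester carbonyl; the triketone tautomerises to the trihydroxy ring of dimer A4.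
- *For:* the crowded A1 oxygen is attached by alkylation. The precursor is a saturated triketo ester with no sensitive ynone, no intermolecular addition and no enol ether geometry to settle. The closure is a plain biomimetic Claisen folding, so the key step is better precedented than the chosen one.
- *Against:* only one ether is gained per ring closure. The most acidic site of A5 is the methylene between the two ketones, and lactonisation through the enol oxygen is the usual fate of such triketides. A4 then has three free hydroxyls on a very electron-rich ring, which must be masked again. After debenzylation, the B4 phenol, flanked by two methoxy groups, has to be coupled to ring C, followed by rings D and E, so three hindered couplings remain.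
- *Comparison:* the chosen route faces a similar competition between carbon and oxygen acylation. In return it forms two ether linkages per ring closure and places the closure one step from the end, so nothing is coupled onto a free polyphenol.

**Alternative 3:** The A4–O and C5–O bonds are cut, leading back to the dideoxy pentamer A7.
- *Forward key step:* iridium-catalysed, sterically governed C–H borylation of A7 at A4 and C5, then oxidation of both C–B bonds in the same pot, gives the diphenol A6.
- *For:* A4–H and C5–H are the only aromatic hydrogens of A7 without an ortho substituent. Every hydrogen of rings B, D and E lies between two oxygen substituents. The selectivity is therefore predictable and the reaction type is well established, which makes this key step more reliable than the one chosen.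
- *Against:* the two oxygens it installs are available in commercial ring building blocks at no cost. A1 and C2 in A7 are as crowded as in the target, so all four hindered diaryl ethers must still be made by couplings before the key step. The step count does not fall.
- *Comparison:* it is stronger in certainty of the key step. The chosen route spends its key step on the real difficulty, the ethers at A1 and B4.

Key step: step 11

**Remarks on the chemistry (assumptions)**
- The cyclisation precursor 17 is carried as the ethyl ester, because 15 is the commercial diazo ester and the alkoxy group is expelled in the ring closure.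
- Compounds 14 and 16 are racemic; their carbinol carbon becomes the C5 carbonyl in step 9.
- Reagent 13 is used as its commercial THF solution.

## Steps

Step 1
Reactants: 1 3,4,5-trimethoxyphenol; 2 4-bromo-3,5-dimethoxybenzaldehyde
Product: 3 3,5-dimethoxy-4-(3,4,5-trimethoxyphenoxy)benzaldehyde
Conditions: CuI (10 mol%), picolinic acid (20 mol%), K3PO4, DMSO, 90 °C
Reagents that add atoms: none
Why: Copper-catalysed Ullmann diaryl ether synthesis; the bromide is activated by the para formyl group, phenol 1 has no ortho substituent, and the picolinic acid ligand system suits aryl halides flanked by ortho groups.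

Step 2
Reactants: 3 3,5-dimethoxy-4-(3,4,5-trimethoxyphenoxy)benzaldehyde
Product: 5 3,5-dimethoxy-4-(3,4,5-trimethoxyphenoxy)phenol, via aryl formate 4 (not isolated)
Conditions: mCPBA, CH2Cl2, 0 °C to rt; then K2CO3 (cat.), MeOH, rt
Reagents that add atoms: 3-chloroperoxybenzoic acid (mCPBA), OOC(=O)c1cccc(Cl)c1
Why: Baeyer–Villiger (Dakin-type) oxidation; the aryl group carries a para aryloxy donor and should migrate in preference to hydride, as 3,4,5-trimethoxyphenyl does, and the formate is then cleaved by transesterification.

Step 3
Reactants: 5 3,5-dimethoxy-4-(3,4,5-trimethoxyphenoxy)phenol; 6 2-bromo-3,5-dimethoxybenzaldehyde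
Product: 7 2-[3,5-dimethoxy-4-(3,4,5-trimethoxyphenoxy)phenoxy]-3,5-dimethoxybenzaldehyde
Conditions: CuI (10 mol%), picolinic acid (20 mol%), K3PO4, DMSO, 90 °C
Reagents that add atoms: none
Why: Ullmann coupling; the ortho formyl group of 6 assists copper insertion into the C–Br bond, and phenol 5 is unsubstituted next to its hydroxyl.

Step 4
Reactants: 7 2-[3,5-dimethoxy-4-(3,4,5-trimethoxyphenoxy)phenoxy]-3,5-dimethoxybenzaldehyde
Product: 9 2-[3,5-dimethoxy-4-(3,4,5-trimethoxyphenoxy)phenoxy]-3,5-dimethoxyphenol, via aryl formate 8 (not isolated)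
Conditions: mCPBA, CH2Cl2, 0 °C to rt; then K2CO3 (cat.), MeOH, rt
Reagents that add atoms: 3-chloroperoxybenzoic acid (mCPBA), OOC(=O)c1cccc(Cl)c1
Why: Baeyer–Villiger oxidation of an ortho-aryloxybenzaldehyde, the usual route to catechol monoethers; the ortho oxygen supports aryl migration, and methanolysis of the formate frees the phenol.

Step 5
Reactants: 9 2-[3,5-dimethoxy-4-(3,4,5-trimethoxyphenoxy)phenoxy]-3,5-dimethoxyphenol; 10 2-chloro-N-methoxy-N-methylacetamide
Product: 11 N-methoxy-N-methyl-2-{2-[3,5-dimethoxy-4-(3,4,5-trimethoxyphenoxy)phenoxy]-3,5-dimethoxyphenoxy}acetamide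
Conditions: K2CO3, NaI (cat.), acetone, reflux
Reagents that add atoms: none
Why: Williamson ether synthesis with an α-chloroamide under Finkelstein catalysis; the N-methoxy-N-methylamide is installed in one step and the ring C oxygen is bonded to an sp3 carbon.

Step 6
Reactants: 11 N-methoxy-N-methyl-2-{2-[3,5-dimethoxy-4-(3,4,5-trimethoxyphenoxy)phenoxy]-3,5-dimethoxyphenoxy}acetamide
Product: 12 2-{2-[3,5-dimethoxy-4-(3,4,5-trimethoxyphenoxy)phenoxy]-3,5-dimethoxyphenoxy}acetaldehyde
Conditions: i-Bu2AlH, THF, −78 °C; aq. potassium sodium tartrate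
Reagents that add atoms: none
Why: Hydride reduction of an N-methoxy-N-methylamide stops at the aldehyde because the chelated tetrahedral aluminium intermediate survives until work-up; no acid is used, so the aryloxyacetaldehyde should not cyclise onto ring C, and 12 is used at once.

Step 7
Reactants: 12 2-{2-[3,5-dimethoxy-4-(3,4,5-trimethoxyphenoxy)phenoxy]-3,5-dimethoxyphenoxy}acetaldehyde; 13 ethynylmagnesium bromide
Product: 14 rac-1-{2-[3,5-dimethoxy-4-(3,4,5-trimethoxyphenoxy)phenoxy]-3,5-dimethoxyphenoxy}but-3-yn-2-ol
Conditions: THF, −78 to 0 °C; sat. aq. NH4Cl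
Reagents that add atoms: none
Why: 1,2-Addition of an alkynyl Grignard reagent to an aldehyde; the carbinol centre forms racemic, which is immaterial because it is oxidised in step 9.

Step 8
Reactants: 14 rac-1-{2-[3,5-dimethoxy-4-(3,4,5-trimethoxyphenoxy)phenoxy]-3,5-dimethoxyphenoxy}but-3-yn-2-ol; 15 ethyl diazoacetate
Product: 16 ethyl rac-6-{2-[3,5-dimethoxy-4-(3,4,5-trimethoxyphenoxy)phenoxy]-3,5-dimethoxyphenoxy}-5-hydroxyhex-3-ynoate
Conditions: CuI (5 mol%), MeCN, rt, slow addition of 15
Reagents that add atoms: none
Why: Copper-catalysed coupling of a terminal alkyne with a diazoacetate (copper acetylide, carbene insertion, protonation) gives the 3-alkynoate without base, so the skipped alkyne should not isomerise to the allenoate; the alkyne is still electron-neutral because C5 is a carbinol.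

Step 9
Reactants: 16 ethyl rac-6-{2-[3,5-dimethoxy-4-(3,4,5-trimethoxyphenoxy)phenoxy]-3,5-dimethoxyphenoxy}-5-hydroxyhex-3-ynoate
Product: 17 ethyl 6-{2-[3,5-dimethoxy-4-(3,4,5-trimethoxyphenoxy)phenoxy]-3,5-dimethoxyphenoxy}-5-oxohex-3-ynoate
Conditions: Dess–Martin periodinane, CH2Cl2, 0 °C to rt
Reagents that add atoms: none
Why: Dess–Martin oxidation of a propargylic alcohol to the ynone under neutral to weakly acidic conditions, so the acidic C2 methylene meets no base; 17 is used without storage, and any allenyl ketone tautomer present reacts at the same carbon in step 11.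

Step 10
Reactants: 18 2,4,6-trimethoxybenzaldehyde
Product: 20 2,4,6-trimethoxyphenol, via aryl formate 19 (not isolated)
Conditions: 30% aq. H2O2, H2SO4 (cat.), MeOH, rt
Reagents that add atoms: hydrogen peroxide, OO
Why: Acid-catalysed Dakin oxidation of a very electron-rich benzaldehyde; the formate is methanolysed in the same pot, and the air-sensitive phenol is made shortly before step 11.

Step 11
Reactants: 17 ethyl 6-{2-[3,5-dimethoxy-4-(3,4,5-trimethoxyphenoxy)phenoxy]-3,5-dimethoxyphenoxy}-5-oxohex-3-ynoate; 20 2,4,6-trimethoxyphenol
Product: 23 2-{2-[3,5-dimethoxy-4-(3,4,5-trimethoxyphenoxy)phenoxy]-3,5-dimethoxyphenoxy}-5-(2,4,6-trimethoxyphenoxy)benzene-1,3-diol, via enol ether 21 (not isolated), via cyclohexenedione 22 (not isolated)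
Conditions: 20 (3 equiv), KOtBu (2.7 equiv), degassed THF–DMSO, 0 °C; then 17, 0 °C to rt; then 60 °C; aq. NH4Cl
Reagents that add atoms: none
Why: Proposed new method: the potassium phenoxide of 20 adds to C3 of ynone 17 (or of its allenyl ketone tautomer, which offers the same carbon), the β position of the ketone, giving enol ether 21 and the O–B1 bond; proton exchange through the phenol/phenoxide buffer then supplies the C6 enolate, acidified by the ketone and the ring C aryloxy group, which attacks the ester carbonyl in a 6-exo-trig Dieckmann closure (B4–B5 bond), expels ethoxide and gives 22, whose enolisation to the resorcinol phenoxide is irreversible. The closest known reactions are the base-mediated oxa-Michael addition of phenols to ynones and the aromatising Dieckmann closure of 3,5-dioxohexanoate enol ethers; their tandem use on a 5-oxohex-3-ynoate has not been shown. No stereocentre is formed, since C6 becomes the aromatic carbon B4. The addition is regioselective because C3 is the only β carbon of the ynone and the central carbon of the allene tautomer. Carbon acylation must win over oxygen acylation, and this is expected from reversibility: the aryloxide is the only nucleophile present in quantity, so exchange at B1 is degenerate, the E and Z forms of 21 interconvert through the C2 dienolate and by addition–elimination, and a pyranone lactone would be reopened at its carbonyl, while only carbon acylation leads to the aromatic sink. Keeping 20 in slight excess over KOtBu leaves no free alkoxide, and the ethoxide released is protonated at once by the product, so the ring A ether should not be exchanged.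

Step 12
Reactants: 23 2-{2-[3,5-dimethoxy-4-(3,4,5-trimethoxyphenoxy)phenoxy]-3,5-dimethoxyphenoxy}-5-(2,4,6-trimethoxyphenoxy)benzene-1,3-diol
Product: 24 2-{4-[2-(3,5-dihydroxy-4-(3,4,5-trihydroxyphenoxy)phenoxy)-3,5-dihydroxyphenoxy]-3,5-dihydroxyphenoxy}benzene-1,3,5-triol (CNP0227069.0)
Conditions: BBr3 (25 equiv), CH2Cl2, −78 °C to rt, argon; MeOH then H2O; reversed-phase purification under argon
Reagents that add atoms: none
Why: Lewis-acid cleavage of aryl methyl ethers with BBr3 (borate formation, then bromide attack on the methyl group); diaryl ether bonds should not be cleaved, and the two free ring B hydroxyls are borylated and released on hydrolysis.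

## Compound list

1 | 3,4,5-trimethoxyphenol | COc1cc(O)cc(OC)c1OC | starting material
2 | 4-bromo-3,5-dimethoxybenzaldehyde | COc1cc(C=O)cc(OC)c1Br | starting material
3 | 3,5-dimethoxy-4-(3,4,5-trimethoxyphenoxy)benzaldehyde | O=Cc1cc(OC)c(Oc2cc(OC)c(OC)c(OC)c2)c(OC)c1 | intermediate
4 | 3,5-dimethoxy-4-(3,4,5-trimethoxyphenoxy)phenyl formate | O=COc1cc(OC)c(Oc2cc(OC)c(OC)c(OC)c2)c(OC)c1 | intermediate
5 | 3,5-dimethoxy-4-(3,4,5-trimethoxyphenoxy)phenol | Oc1cc(OC)c(Oc2cc(OC)c(OC)c(OC)c2)c(OC)c1 | intermediate
6 | 2-bromo-3,5-dimethoxybenzaldehyde | COc1cc(OC)c(Br)c(C=O)c1 | starting material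
7 | 2-[3,5-dimethoxy-4-(3,4,5-trimethoxyphenoxy)phenoxy]-3,5-dimethoxybenzaldehyde | O=Cc1cc(OC)cc(OC)c1Oc1cc(OC)c(Oc2cc(OC)c(OC)c(OC)c2)c(OC)c1 | intermediate
8 | 2-[3,5-dimethoxy-4-(3,4,5-trimethoxyphenoxy)phenoxy]-3,5-dimethoxyphenyl formate | O=COc1cc(OC)cc(OC)c1Oc1cc(OC)c(Oc2cc(OC)c(OC)c(OC)c2)c(OC)c1 | intermediate
9 | 2-[3,5-dimethoxy-4-(3,4,5-trimethoxyphenoxy)phenoxy]-3,5-dimethoxyphenol | Oc1cc(OC)cc(OC)c1Oc1cc(OC)c(Oc2cc(OC)c(OC)c(OC)c2)c(OC)c1 | intermediate
10 | 2-chloro-N-methoxy-N-methylacetamide | CON(C)C(=O)CCl | starting material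
11 | N-methoxy-N-methyl-2-{2-[3,5-dimethoxy-4-(3,4,5-trimethoxyphenoxy)phenoxy]-3,5-dimethoxyphenoxy}acetamide | CON(C)C(=O)COc1cc(OC)cc(OC)c1Oc1cc(OC)c(Oc2cc(OC)c(OC)c(OC)c2)c(OC)c1 | intermediate
12 | 2-{2-[3,5-dimethoxy-4-(3,4,5-trimethoxyphenoxy)phenoxy]-3,5-dimethoxyphenoxy}acetaldehyde | O=CCOc1cc(OC)cc(OC)c1Oc1cc(OC)c(Oc2cc(OC)c(OC)c(OC)c2)c(OC)c1 | intermediate
13 | ethynylmagnesium bromide | C#C[Mg]Br | starting material
14 | rac-1-{2-[3,5-dimethoxy-4-(3,4,5-trimethoxyphenoxy)phenoxy]-3,5-dimethoxyphenoxy}but-3-yn-2-ol | C#CC(O)COc1cc(OC)cc(OC)c1Oc1cc(OC)c(Oc2cc(OC)c(OC)c(OC)c2)c(OC)c1 | intermediate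
15 | ethyl diazoacetate | CCOC(=O)C=[N+]=[N-] | starting material
16 | ethyl rac-6-{2-[3,5-dimethoxy-4-(3,4,5-trimethoxyphenoxy)phenoxy]-3,5-dimethoxyphenoxy}-5-hydroxyhex-3-ynoate | CCOC(=O)CC#CC(O)COc1cc(OC)cc(OC)c1Oc1cc(OC)c(Oc2cc(OC)c(OC)c(OC)c2)c(OC)c1 | intermediate
17 | ethyl 6-{2-[3,5-dimethoxy-4-(3,4,5-trimethoxyphenoxy)phenoxy]-3,5-dimethoxyphenoxy}-5-oxohex-3-ynoate | CCOC(=O)CC#CC(=O)COc1cc(OC)cc(OC)c1Oc1cc(OC)c(Oc2cc(OC)c(OC)c(OC)c2)c(OC)c1 | intermediate
18 | 2,4,6-trimethoxybenzaldehyde | COc1cc(OC)c(C=O)c(OC)c1 | starting material
19 | 2,4,6-trimethoxyphenyl formate | COc1cc(OC)c(OC=O)c(OC)c1 | intermediate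
20 | 2,4,6-trimethoxyphenol | COc1cc(OC)c(O)c(OC)c1 | intermediate
21 | ethyl (3E)-6-{2-[3,5-dimethoxy-4-(3,4,5-trimethoxyphenoxy)phenoxy]-3,5-dimethoxyphenoxy}-5-oxo-3-(2,4,6-trimethoxyphenoxy)hex-3-enoate (the isomer that cyclises; in equilibrium with the Z form) | CCOC(=O)C/C(Oc1c(OC)cc(OC)cc1OC)=C\C(=O)COc1cc(OC)cc(OC)c1Oc1cc(OC)c(Oc2cc(OC)c(OC)c(OC)c2)c(OC)c1 | intermediate
22 | 2-{2-[3,5-dimethoxy-4-(3,4,5-trimethoxyphenoxy)phenoxy]-3,5-dimethoxyphenoxy}-5-(2,4,6-trimethoxyphenoxy)cyclohex-4-ene-1,3-dione (racemic at C2, transient) | O=C1CC(Oc2c(OC)cc(OC)cc2OC)=CC(=O)C1Oc1cc(OC)cc(OC)c1Oc1cc(OC)c(Oc2cc(OC)c(OC)c(OC)c2)c(OC)c1 | intermediate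
23 | 2-{2-[3,5-dimethoxy-4-(3,4,5-trimethoxyphenoxy)phenoxy]-3,5-dimethoxyphenoxy}-5-(2,4,6-trimethoxyphenoxy)benzene-1,3-diol | Oc1cc(Oc2c(OC)cc(OC)cc2OC)cc(O)c1Oc1cc(OC)cc(OC)c1Oc1cc(OC)c(Oc2cc(OC)c(OC)c(OC)c2)c(OC)c1 | intermediate
24 | 2-{4-[2-(3,5-dihydroxy-4-(3,4,5-trihydroxyphenoxy)phenoxy)-3,5-dihydroxyphenoxy]-3,5-dihydroxyphenoxy}benzene-1,3,5-triol | Oc1cc(O)c(Oc2cc(O)c(Oc3cc(O)cc(O)c3Oc3cc(O)c(Oc4cc(O)c(O)c(O)c4)c(O)c3)c(O)c2)c(O)c1 | target

## Step count and least certain steps

Total step count: 12. Longest linear sequence: 11 steps (steps 1 to 9, 11 and 12, from 1 and 2 to 24); step 10 is a one-step side branch.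

**Step 11 (key step, proposed new method).** The resting anion of 21 is the C2 dienolate, not the C6 enolate needed for ring closure. Lactonisation through the ketone oxygen may therefore outrun carbon acylation. The ring A aryloxy group may also be lost by addition–elimination if any alkoxide accumulates, and the ynone may oligomerise before the phenoxide has added. The fallback uses known couplings and sets out from 9. Ullmann coupling of 9 with 2 (CuI, picolinic acid, K3PO4, DMSO) should give 4-{2-[3,5-dimethoxy-4-(3,4,5-trimethoxyphenoxy)phenoxy]-3,5-dimethoxyphenoxy}-3,5-dimethoxybenzaldehyde F1. Baeyer–Villiger oxidation with mCPBA should give the aryl formate F2, and methanolysis the ring B phenol F3. A second Ullmann coupling of F3 with commercial 2-iodo-1,3,5-trimethoxybenzene should give the fully methylated pentamer F4. BBr3 then cleaves all twelve methyl ethers, and the fallback rejoins the route at 24. It costs two hindered couplings, which the main route is built to avoid.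

**Step 8.** Insertion of the copper carbenoid into the free propargylic O–H bond and carbene dimerisation may compete with coupling at the alkyne terminus. The fallback sets out from 11. Addition of lithiated tert-butyl(but-3-yn-1-yloxy)dimethylsilane (n-BuLi, THF, −78 °C) should give the silyl ether ynone F5. Desilylation with HF·pyridine should give the hydroxy ynone F6. Jones oxidation (CrO3, H2SO4, acetone, 0 °C) should give the ynone acid F7. Fischer esterification with ethanol and catalytic H2SO4 rejoins the route at 17, bypassing 12, 14 and 16.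

**Step 4.** Ring C offers only an ortho aryloxy donor and two meta methoxy groups, so hydride migration in the Criegee intermediate (leading to the benzoic acid) may compete with aryl migration. Excess peracid may also attack the electron-rich rings. The fallback sets out from 7. Addition of MeMgBr should give the carbinol F8, and Dess–Martin oxidation the methyl ketone F9. Baeyer–Villiger oxidation of F9, in which aryl migrates in preference to methyl, should give the aryl acetate F10. Methanolysis (K2CO3, MeOH) rejoins the route at 9.

**Step 1.** The bromide of 2 lies between two methoxy groups and, unlike 6, has no ortho carbonyl group to assist copper. Slow insertion may let hydrodebromination of 2 and oxidative degradation of phenol 1 take over. The fallback reverses the polarity in a Chan–Lam coupling. It sets out from no numbered compound: commercial 4-hydroxy-3,5-dimethoxybenzaldehyde and (3,4,5-trimethoxyphenyl)boronic acid replace 1 and 2. With Cu(OAc)2, pyridine and 4 Å molecular sieves in CH2Cl2 under air, the coupling should rejoin the route at 3 in one step.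

**Step 12.** Cleavage of ten methyl ethers may stop at partly methylated mixtures, and the dodecaphenol may be oxidised during aqueous work-up and chromatography. The fallback sets out from 23. After the same BBr3 treatment the crude product is acetylated (Ac2O, pyridine) to the dodecaacetate F11, which can be purified on silica. Acid-catalysed methanolysis (HCl in degassed MeOH) rejoins the route at 24.

## Further compounds

F1 | step 11 | 4-{2-[3,5-dimethoxy-4-(3,4,5-trimethoxyphenoxy)phenoxy]-3,5-dimethoxyphenoxy}-3,5-dimethoxybenzaldehyde | O=Cc1cc(OC)c(Oc2cc(OC)cc(OC)c2Oc2cc(OC)c(Oc3cc(OC)c(OC)c(OC)c3)c(OC)c2)c(OC)c1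
F2 | step 11 | 4-{2-[3,5-dimethoxy-4-(3,4,5-trimethoxyphenoxy)phenoxy]-3,5-dimethoxyphenoxy}-3,5-dimethoxyphenyl formate | O=COc1cc(OC)c(Oc2cc(OC)cc(OC)c2Oc2cc(OC)c(Oc3cc(OC)c(OC)c(OC)c3)c(OC)c2)c(OC)c1
F3 | step 11 | 4-{2-[3,5-dimethoxy-4-(3,4,5-trimethoxyphenoxy)phenoxy]-3,5-dimethoxyphenoxy}-3,5-dimethoxyphenol | Oc1cc(OC)c(Oc2cc(OC)cc(OC)c2Oc2cc(OC)c(Oc3cc(OC)c(OC)c(OC)c3)c(OC)c2)c(OC)c1
F4 | step 11 | dodeca-O-methyl ether of 24 (fully methylated pentamer) | COc1cc(OC)c(Oc2cc(OC)c(Oc3cc(OC)cc(OC)c3Oc3cc(OC)c(Oc4cc(OC)c(OC)c(OC)c4)c(OC)c3)c(OC)c2)c(OC)c1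
F5 | step 8 | 6-[(tert-butyldimethylsilyl)oxy]-1-{2-[3,5-dimethoxy-4-(3,4,5-trimethoxyphenoxy)phenoxy]-3,5-dimethoxyphenoxy}hex-3-yn-2-one | CC(C)(C)[Si](C)(C)OCCC#CC(=O)COc1cc(OC)cc(OC)c1Oc1cc(OC)c(Oc2cc(OC)c(OC)c(OC)c2)c(OC)c1
F6 | step 8 | 6-hydroxy-1-{2-[3,5-dimethoxy-4-(3,4,5-trimethoxyphenoxy)phenoxy]-3,5-dimethoxyphenoxy}hex-3-yn-2-one | OCCC#CC(=O)COc1cc(OC)cc(OC)c1Oc1cc(OC)c(Oc2cc(OC)c(OC)c(OC)c2)c(OC)c1
F7 | step 8 | 6-{2-[3,5-dimethoxy-4-(3,4,5-trimethoxyphenoxy)phenoxy]-3,5-dimethoxyphenoxy}-5-oxohex-3-ynoic acid | OC(=O)CC#CC(=O)COc1cc(OC)cc(OC)c1Oc1cc(OC)c(Oc2cc(OC)c(OC)c(OC)c2)c(OC)c1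
F8 | step 4 | rac-1-{2-[3,5-dimethoxy-4-(3,4,5-trimethoxyphenoxy)phenoxy]-3,5-dimethoxyphenyl}ethan-1-ol | CC(O)c1cc(OC)cc(OC)c1Oc1cc(OC)c(Oc2cc(OC)c(OC)c(OC)c2)c(OC)c1
F9 | step 4 | 1-{2-[3,5-dimethoxy-4-(3,4,5-trimethoxyphenoxy)phenoxy]-3,5-dimethoxyphenyl}ethan-1-one | CC(=O)c1cc(OC)cc(OC)c1Oc1cc(OC)c(Oc2cc(OC)c(OC)c(OC)c2)c(OC)c1
F10 | step 4 | 2-[3,5-dimethoxy-4-(3,4,5-trimethoxyphenoxy)phenoxy]-3,5-dimethoxyphenyl acetate | CC(=O)Oc1cc(OC)cc(OC)c1Oc1cc(OC)c(Oc2cc(OC)c(OC)c(OC)c2)c(OC)c1
F0 | step 1 | none | none
F11 | step 12 | dodecaacetate of 24 | CC(=O)Oc1cc(OC(C)=O)c(Oc2cc(OC(C)=O)c(Oc3cc(OC(C)=O)cc(OC(C)=O)c3Oc3cc(OC(C)=O)c(Oc4cc(OC(C)=O)c(OC(C)=O)c(OC(C)=O)c4)c(OC(C)=O)c3)c(OC(C)=O)c2)c(OC(C)=O)c1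
A1 | alternative 1 | 1-[2,6-dimethoxy-4-(2,4,6-trimethoxyphenoxy)phenoxy]-2-iodo-3,5-dimethoxybenzene | COc1cc(OC)c(I)c(Oc2c(OC)cc(Oc3c(OC)cc(OC)cc3OC)cc2OC)c1
A2 | alternative 1 | 2,6-dimethoxy-4-(2,4,6-trimethoxyphenoxy)phenol | COc1cc(Oc2c(OC)cc(OC)cc2OC)cc(OC)c1O
A3 | alternative 1 | 3,5-dimethoxy-2-(trimethylsilyl)phenyl trifluoromethanesulfonate | COc1cc(OC)c([Si](C)(C)C)c(OS(=O)(=O)C(F)(F)F)c1
A4 | alternative 2 | 2-[4-(benzyloxy)-3,5-dimethoxyphenoxy]benzene-1,3,5-triol | Oc1cc(O)c(Oc2cc(OC)c(OCc3ccccc3)c(OC)c2)c(O)c1
A5 | alternative 2 | methyl 6-[4-(benzyloxy)-3,5-dimethoxyphenoxy]-3,5-dioxohexanoate | COC(=O)CC(=O)CC(=O)COc1cc(OC)c(OCc2ccccc2)c(OC)c1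
A6 | alternative 3 | deca-O-methyl pentamer with free hydroxyls at A4 and C5 | COc1cc(O)cc(OC)c1Oc1cc(OC)c(Oc2cc(O)cc(OC)c2Oc2cc(OC)c(Oc3cc(OC)c(OC)c(OC)c3)c(OC)c2)c(OC)c1
A7 | alternative 3 | dideoxy pentamer lacking the A4 and C5 oxygens | COc1cccc(OC)c1Oc1cc(OC)c(Oc2cccc(OC)c2Oc2cc(OC)c(Oc3cc(OC)c(OC)c(OC)c3)c(OC)c2)c(OC)c1
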